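Per hour, at one temperature and in these runs, chains take a nearly fixed share of whatever free monomer stands in the flask, and that share is the quick number you asked for; your hunch, that impurity consumes monomer one for one, is tested below.

the same everywhere: initiator 0.50 mM
- Sunday's: free monomer 0.10 M; protic impurity 0.028 M; temperature 80 °C; run made earlier
- Wednesday's: free monomer 0.10 M; protic impurity 0.044 M; temperature 92 °C; run made earlier
- Friday's: free monomer 0.050 M; protic impurity 0.020 M; temperature 80 °C; run made earlier
- alder: free monomer 0.10 M; protic impurity 0.0200 M; temperature 100 °C; time 6.0 h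
- cedar: free monomer 0.10 M; protic impurity 0.0200 M; at 100 °C until 80 min, from then on at 85 °C; time 6.0 h
- elm: free monomer 0.10 M; protic impurity 0.0200 M; temperature 85 °C; time 6.0 h

| run | time / h | monomer in chains / % | free monomer / % |
|---|---|---|---|
| Sunday's | 0.833 | 2.8 | 87.2 |
| Sunday's | 2.50 | 6.4 | 72.7 |
| Sunday's | 4.00 | 9.3 | 65.3 |
| Sunday's | 6.00 | 12.7 | 58.2 |
| Sunday's | 10.0 | 20.1 | 51.0 |
| Sunday's | 15.0 | 26.9 | 42.3 |
| Wednesday's | 0.333 | 2.5 | 84.1 |
| Wednesday's | 1.00 | 6.1 | 66.2 |
| Wednesday's | 1.50 | 9.3 | 57.3 |
| Wednesday's | 2.50 | 13.3 | 47.4 |
| Wednesday's | 4.00 | 18.3 | 38.9 |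
| Wednesday's | 5.00 | 21.6 | 34.7 |
| Wednesday's | 6.00 | 24.0 | 31.4 |
| Friday's | 4.00 | 9.8 | 65.3 |
| Friday's | 6.00 | 13.6 | 56.3 |
| Friday's | 10.0 | 19.2 | 45.3 |
| Friday's | 15.0 | 25.3 | 36.9 |

(readings scatter by 0.5 percentage points)

- the flask with the highest amount of monomer in chains, in percent of the free monomer charged ("all alike" if they lie within 1.5 percentage points) (alder / cedar / elm / all alike)
- final monomer in chains, as a percentage of the free monomer charged, in alder
- final monomer in chains, as a percentage of the free monomer charged, in cedar
- final monomer in chains, as a percentage of the free monomer charged, in elm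



The hunch fits the readings. At Wednesday's last reading 44.6% of the monomer charged stands in neither column, and Wednesday's impurity charge is 44.0% of it, which I read as impurity taking monomer one for one. On that reading the impurity of each new recipe takes its own charge, and I reckon with the 80.0% beyond that as open to chains.

Now freeze whatever carries the growth at this initiator charge, and growth becomes pseudo-first-order. Late stretches of the runs, reading chains gained per hour over mean free monomer, give 0.0314 /h on Sunday and 0.0776 /h on Wednesday. Friday, on half the monomer, reads 0.0279 /h, close to Sunday's at the same temperature.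

With the logarithm taken as straight in temperature, the growth constant at 85 °C is 0.0458 /h, and at 100 °C, by extrapolation, 0.142 /h.

Constant times time, summed over the legs, is the exposure: 0.851 for alder, 0.403 for cedar, 0.275 for elm. In this reckoning chains are the monomer left for them times one minus the exponential of minus the exposure. My reckoning is alder 45.8%, cedar 26.5%, elm 19.2%.

The forecast gives alder 47.5% (39% to 54%), cedar 28% (24.5% to 31.5%) and elm 20% (18.5% to 21.8%), names alder highest, stands above this reckoning in each flask, and warns: “The 100 °C figures are extrapolated, so they are less certain.”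

The flasks give 47.2% in alder, 28.2% in cedar and 20.0% in elm, with alder highest; the reckoning sits 1.4 percentage points, 1.7 points and 0.80 points low.

    initiator → 2 initiating radical (k = 0.0164 /h, Ea = 115 kJ/mol)
    free monomer + initiating radical → growing radical + monomer in chains (k = 1.60 × 10⁵ /M/s, Ea = 13.0 kJ/mol)
    free monomer + growing radical → monomer in chains + growing radical, rate k3*[growing radical]*[free monomer] (k = 12800 /M/s, Ea = 39.0 kJ/mol)
    2 growing radical → dead chain (k = 2.00 × 10⁸ /M/s, Ea = 13.0 kJ/mol)
    2 free monomer → homo dimer (k = 0.101 /M/h, Ea = 87.0 kJ/mol)
    free monomer → decomposition product (k = 6.63 × 10⁻⁴ /h, Ea = 124 kJ/mol)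
    protic impurity + free monomer → quenched substrate (k = 17.9 /M/h, Ea = 58.0 kJ/mol)
    (constants at 100 °C)

Elm ends at 20.0% because growing radicals pair off into dead chains; the same flask without that step reaches 98.0%. Cedar's growing radical, at 85 °C, stands at 1.66 × 10⁻⁹ M after 6.00 h and 1.61 × 10⁻⁹ M after 25.0 h, nearly constant, and 0.0458 /h keeps serving. After cedar's change of temperature it gives 12 points of new chains, against 12 points found. Carried on to the later reading of cedar, it takes free monomer from 49.4% to 20.7%, and that reading shows 20.1%.

The earlier runs and the new flask were computed with made-up constants, and the scatter is random.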